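The dihydrofuran ring is cut at C3–C2 and O1–C2, so that C2 arrives as a one-carbon ylide unit between a benzylic carbon and a phenolic oxygen. The key step exploits that C3 is a CH2 group ortho to O1 on the benzene ring, i.e. the exocyclic carbon of an o-quinone methide, and that C2 bears oxygen. In one operation the methide released from 6-bromo-3-methoxy-2-(tosylmethyl)phenol adds an ester-stabilised sulfonium ylide at C3 and O1 then displaces dimethyl sulfide at C2, forming the ring, both bonds and the C2 stereocentre under a chiral bis-urea. The ester is later methylated to the carbinol and the C7 bromine exchanged for the hydroxycinnamoyl ketone.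

Key step: step 4

Assumption: the sense of induction of the bis-urea in step 4 cannot be taken from precedent, so the catalyst (one mixing of commercial enantiopure trans-cyclohexane-1,2-diamine with 3,5-bis(trifluoromethyl)phenyl isocyanate, not counted as a step) is used as the enantiomer leading to (2R)-9, chosen from the sense that the first run shows.

Step 1
Reactants: 1 2-bromo-5-methoxyphenol
Product: 2 3-bromo-2-hydroxy-6-methoxybenzaldehyde
Conditions: MgCl2 (2 equiv), Et3N (2.5 equiv), (CH2O)n (4 equiv), THF, reflux; then 1 M HCl
Reagents that add atoms: paraformaldehyde (reacts as formaldehyde), C=O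
Why: Magnesium-phenoxide-directed ortho-formylation (Casiraghi–Skattebøl reaction) delivers formaldehyde only to a free ortho carbon, and since the other ortho position carries bromine the aldehyde can only enter between OH and OMe, a second formaldehyde accepting the hydride that turns the hydroxymethyl stage into the aldehyde.

Step 2
Reactants: 2 3-bromo-2-hydroxy-6-methoxybenzaldehyde
Product: 3 6-bromo-2-(hydroxymethyl)-3-methoxyphenol
Conditions: NaBH4 (1 equiv), THF–MeOH, 0 °C; aq. NH4Cl
Reagents that add atoms: none
Why: Chemoselective borohydride reduction of the aryl aldehyde to the salicyl alcohol, to which aryl bromide, phenol and methyl ether are inert.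

Step 3
Reactants: 3 6-bromo-2-(hydroxymethyl)-3-methoxyphenol
Product: 4 6-bromo-3-methoxy-2-(tosylmethyl)phenol
Conditions: TolSO2Na (3 equiv), HCO2H–H2O, rt
Reagents that add atoms: sodium p-toluenesulfinate, Cc1ccc(cc1)S(=O)[O-].[Na+]
Why: Acid-promoted SN1-type substitution, in which the benzylic alcohol flanked by OH and OMe ionises readily to a protonated o-quinone methide that the sulfinate captures through sulfur to give the thermodynamically preferred sulfone.

Step 4
Reactants: 4 6-bromo-3-methoxy-2-(tosylmethyl)phenol; 5 (2-ethoxy-2-oxoethyl)dimethylsulfonium bromide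
Product: 9 ethyl (2R)-7-bromo-4-methoxy-2,3-dihydro-1-benzofuran-2-carboxylate, via ethyl (dimethylsulfaniumyl)acetate ylide 6 (not isolated), via 6-bromo-3-methoxy-o-quinone methide 7 (not isolated), via phenoxide–sulfonium betaine 8 (not isolated)
Conditions: 5 (1.5 equiv), Cs2CO3 (3 equiv, powder), bis-urea catalyst [1,1'-(trans-cyclohexane-1,2-diyl)bis(3-(3,5-bis(trifluoromethyl)phenyl)urea), 20 mol%, enantiomer that gives (2R)-9], CH2Cl2, −20 → 0 °C
Reagents that add atoms: none
Why: Proposed new method: solid Cs2CO3 converts 5 into ylide 6 and 4 into its phenoxide, which expels p-toluenesulfinate (E1cB) to give methide 7; 6 adds through carbon to the exocyclic CH2 of 7 (C3–C2) with re-aromatisation to betaine 8, and the phenoxide of 8 displaces dimethyl sulfide from C2 (O1–C2). The closest known reaction is the formal [4+1] annulation of stabilised sulfonium ylides with o-quinone methides released from 2-(tosylalkyl)phenols, established in racemic form and, with chiral hydrogen-bond donors, in enantioselective form for methides bearing a C3 substituent; new here is enantiocontrol when C3 is CH2, where the stereocentre lies on the former ylide carbon. The furan ring closes by 5-exo-tet SN2 displacement with inversion at C2. C2, the only stereocentre, is controlled by the bis-urea, which is expected to hold the methide/phenoxide oxygen with one urea and the ylide/ester carbonyl with the other, so that the face of the ylide carbon is selected in the C–C bond formation and, since the acidic α-sulfonio C–H lets the epimers of 8 interconvert, the faster-closing catalyst-bound epimer is drained (dynamic kinetic resolution). The step needs a single C-alkylation at the methide carbon followed by O-closure onto the same ylide carbon, which the substrate secures because the CH2 terminus is the only electrophilic site of 7 and the unmasked phenoxide sits five atoms from the sulfonium carbon, while slow methide release by the heterogeneous base into excess 6 disfavours a second addition and oligomerisation. The product must not epimerise, and its α-aryloxy ester C–H is far too weak an acid for solid carbonate at this temperature.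

Step 5
Reactants: 9 ethyl (2R)-7-bromo-4-methoxy-2,3-dihydro-1-benzofuran-2-carboxylate
Product: 11 2-[(2R)-7-bromo-4-methoxy-2,3-dihydro-1-benzofuran-2-yl]propan-2-ol, via 1-[(2R)-7-bromo-4-methoxy-2,3-dihydro-1-benzofuran-2-yl]ethan-1-one 10 (not isolated)
Conditions: MeMgBr (3.5 equiv), THF, −20 → 0 °C; sat. NH4Cl
Reagents that add atoms: methylmagnesium bromide, C[Mg]Br
Why: Double Grignard addition to the ester via ketone 10 gives the tertiary carbinol, the C2 configuration being retained because addition to the chelating α-alkoxy carbonyl outpaces enolisation, and the aryl bromide does not react with MeMgBr.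

Step 6
Reactants: 12 4-[(tert-butyldimethylsilyl)oxy]benzaldehyde; 13 diethyl {2-[methoxy(methyl)amino]-2-oxoethyl}phosphonate
Product: 14 (2E)-3-{4-[(tert-butyldimethylsilyl)oxy]phenyl}-N-methoxy-N-methylprop-2-enamide
Conditions: NaH (1.1 equiv), 13 (1.1 equiv), THF, 0 °C → rt; sat. NH4Cl
Reagents that add atoms: none
Why: Horner–Wadsworth–Emmons olefination of the aryl aldehyde with the stabilised Weinreb-amide phosphonate anion, which gives the E-alkene and leaves the aryl silyl ether intact.

Step 7
Reactants: 11 2-[(2R)-7-bromo-4-methoxy-2,3-dihydro-1-benzofuran-2-yl]propan-2-ol; 14 (2E)-3-{4-[(tert-butyldimethylsilyl)oxy]phenyl}-N-methoxy-N-methylprop-2-enamide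
Product: 16 (2E)-3-{4-[(tert-butyldimethylsilyl)oxy]phenyl}-1-[(2R)-2-(2-hydroxypropan-2-yl)-4-methoxy-2,3-dihydro-1-benzofuran-7-yl]prop-2-en-1-one, via C7-lithio lithium alkoxide 15 (not isolated)
Conditions: MeLi (1.05 equiv), THF, −78 °C; n-BuLi (1.1 equiv), −78 °C; then 14 (1.3 equiv), −78 → −20 °C; sat. NH4Cl
Reagents that add atoms: none
Why: MeLi first converts the tertiary OH into its lithium alkoxide so that the aryllithium made by Br–Li exchange with n-BuLi is not quenched, and this aryllithium adds 1,2 to the Weinreb amide, whose N-methoxy chelate holds the tetrahedral adduct until work-up (Weinreb ketone synthesis), leaving the E-alkene, the silyl ether and C2 untouched.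

Step 8
Reactants: 16 (2E)-3-{4-[(tert-butyldimethylsilyl)oxy]phenyl}-1-[(2R)-2-(2-hydroxypropan-2-yl)-4-methoxy-2,3-dihydro-1-benzofuran-7-yl]prop-2-en-1-one
Product: 17 (2E)-3-(4-hydroxyphenyl)-1-[(2R)-2-(2-hydroxypropan-2-yl)-4-methoxy-2,3-dihydro-1-benzofuran-7-yl]prop-2-en-1-one
Conditions: TBAF (1.1 equiv), AcOH (1.1 equiv), THF, 0 °C
Reagents that add atoms: none
Why: Fluoride-mediated cleavage of the phenolic silyl ether, buffered with acetic acid so that the enone, its E-geometry and the tertiary alcohol are unaffected.

Compound list
1 | 2-bromo-5-methoxyphenol | COc1ccc(Br)c(O)c1 | starting material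
2 | 3-bromo-2-hydroxy-6-methoxybenzaldehyde | COc1ccc(Br)c(O)c1C=O | intermediate
3 | 6-bromo-2-(hydroxymethyl)-3-methoxyphenol | COc1ccc(Br)c(O)c1CO | intermediate
4 | 6-bromo-3-methoxy-2-(tosylmethyl)phenol | COc1ccc(Br)c(O)c1CS(=O)(=O)c1ccc(C)cc1 | intermediate
5 | (2-ethoxy-2-oxoethyl)dimethylsulfonium bromide | CCOC(=O)C[S+](C)C.[Br-] | starting material
6 | ethyl (dimethylsulfaniumyl)acetate ylide | CCOC(=O)[CH-][S+](C)C | intermediate
7 | 6-bromo-3-methoxy-2-methylidenecyclohexa-3,5-dien-1-one (o-quinone methide) | COC1=CC=C(Br)C(=O)C1=C | intermediate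
8 | 6-bromo-2-[2-(dimethylsulfaniumyl)-3-ethoxy-3-oxopropyl]-3-methoxyphenolate (betaine, epimers at the sulfonium carbon interconverting) | CCOC(=O)C(Cc1c(OC)ccc(Br)c1[O-])[S+](C)C | intermediate
9 | ethyl (2R)-7-bromo-4-methoxy-2,3-dihydro-1-benzofuran-2-carboxylate | COc1ccc(Br)c2c1C[C@H](C(=O)OCC)O2 | intermediate
10 | 1-[(2R)-7-bromo-4-methoxy-2,3-dihydro-1-benzofuran-2-yl]ethan-1-one | COc1ccc(Br)c2c1C[C@H](C(C)=O)O2 | intermediate
11 | 2-[(2R)-7-bromo-4-methoxy-2,3-dihydro-1-benzofuran-2-yl]propan-2-ol | COc1ccc(Br)c2c1C[C@H](C(C)(C)O)O2 | intermediate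
12 | 4-[(tert-butyldimethylsilyl)oxy]benzaldehyde | O=Cc1ccc(O[Si](C)(C)C(C)(C)C)cc1 | starting material
13 | diethyl {2-[methoxy(methyl)amino]-2-oxoethyl}phosphonate | CCOP(=O)(CC(=O)N(C)OC)OCC | starting material
14 | (2E)-3-{4-[(tert-butyldimethylsilyl)oxy]phenyl}-N-methoxy-N-methylprop-2-enamide | CON(C)C(=O)/C=C/c1ccc(O[Si](C)(C)C(C)(C)C)cc1 | intermediate
15 | lithium 2-[(2R)-7-lithio-4-methoxy-2,3-dihydro-1-benzofuran-2-yl]propan-2-olate | COc1ccc([Li])c2c1C[C@H](C(C)(C)O[Li])O2 | intermediate
16 | (2E)-3-{4-[(tert-butyldimethylsilyl)oxy]phenyl}-1-[(2R)-2-(2-hydroxypropan-2-yl)-4-methoxy-2,3-dihydro-1-benzofuran-7-yl]prop-2-en-1-one | COc1ccc(C(=O)/C=C/c2ccc(O[Si](C)(C)C(C)(C)C)cc2)c2c1C[C@H](C(C)(C)O)O2 | intermediate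
17 | (2E)-3-(4-hydroxyphenyl)-1-[(2R)-2-(2-hydroxypropan-2-yl)-4-methoxy-2,3-dihydro-1-benzofuran-7-yl]prop-2-en-1-one | COc1ccc(C(=O)/C=C/c2ccc(O)cc2)c2c1C[C@H](C(C)(C)O)O2 | target

Total step count: 8. Longest linear sequence: 7 steps (steps 1, 2, 3, 4, 5, 7 and 8, from 1 to 17).

Steps most likely to fail

1. Step 4 (Proposed new method). Enantioselection at C2 may be poor, because addition of free ylide to unbound methide and unassisted ring closure can outrun the catalyst-bound pathway; a second methide may also alkylate the betaine. Fallback, known chemistry: setting out from 4 and 5, the annulation is run without any chiral additive (Cs2CO3, MeCN, rt), which is the established racemic reaction and should give ethyl (2RS)-7-bromo-4-methoxy-2,3-dihydro-1-benzofuran-2-carboxylate F1. The enantiomers are then separated by preparative chromatography on a polysaccharide-based chiral stationary phase, and the (2R)-enantiomer re-enters the route as compound 9. Its configuration is assigned by anomalous-dispersion X-ray analysis with bromine as heavy atom. The (2S)-enantiomer can be racemised with catalytic NaOEt in EtOH and passed through again.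

2. Step 7. The aryllithium may be protonated before acyl transfer (loss of the bromine handle), or it may add in conjugate fashion to the cinnamoyl double bond instead of the amide carbonyl. Fallback: setting out from 11, Stille coupling with tributyl(1-ethoxyvinyl)stannane (Pd(PPh3)4, toluene, 100 °C) should give 2-[(2R)-7-(1-ethoxyethenyl)-4-methoxy-2,3-dihydro-1-benzofuran-2-yl]propan-2-ol F2. Hydrolysis with 1 M HCl in THF at rt gives 1-[(2R)-2-(2-hydroxypropan-2-yl)-4-methoxy-2,3-dihydro-1-benzofuran-7-yl]ethan-1-one F3. Claisen–Schmidt condensation of F3 with commercial 4-hydroxybenzaldehyde (KOH, EtOH, rt) then forms the E-enone and comes back to the route at the target 17, without organolithium or silyl protection.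

3. Step 3. The benzylic cation may condense with the electron-rich ring of a second molecule (oligomer formation) in competition with capture by the sulfinate. Fallback: setting out from aldehyde 2, reductive amination with dimethylamine (NaBH(OAc)3, 1,2-dichloroethane, rt) should give the Mannich base 6-bromo-2-[(dimethylamino)methyl]-3-methoxyphenol F4. Heating F4 with sodium p-toluenesulfinate in aqueous DMF (100 °C) releases the methide thermally under non-acidic conditions and exchanges dimethylamine for the sulfinate, returning to the route at 4.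

Further compounds
F1 | step 4 | ethyl (2RS)-7-bromo-4-methoxy-2,3-dihydro-1-benzofuran-2-carboxylate (racemate) | CCOC(=O)C1Cc2c(OC)ccc(Br)c2O1
F2 | step 7 | 2-[(2R)-7-(1-ethoxyethenyl)-4-methoxy-2,3-dihydro-1-benzofuran-2-yl]propan-2-ol | COc1ccc(C(=C)OCC)c2c1C[C@H](C(C)(C)O)O2
F3 | step 7 | 1-[(2R)-2-(2-hydroxypropan-2-yl)-4-methoxy-2,3-dihydro-1-benzofuran-7-yl]ethan-1-one | COc1ccc(C(C)=O)c2c1C[C@H](C(C)(C)O)O2
F4 | step 3 | 6-bromo-2-[(dimethylamino)methyl]-3-methoxyphenol | COc1ccc(Br)c(O)c1CN(C)C
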